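At the time of reading, 30 min, this flask is far past its last reading at 6.00 min, so what you need is where it stops, not how fast it goes.

| setting | epsilon | flask |
|---|---|---|
| Q | 0.10 M | 0.10 M |
| J | 1 equiv | 1.00 equiv |
| remark | the very flask that is asked about, followed so far |  |
| time |  | 30 min |

- epsilon (time / min: Q / %, L / %, E / %): 0.417: 66.3, 21.9, 2.0; 1.33: 38.5, 34.8, 9.5; 2.00: 33.4, 38.4, 13.9; 3.00: 27.6, 39.7, 17.5; 5.00: 23.9, 38.7, 20.5; 6.00: 25.1, 39.0, 22.8

(scatter of a reading: 1 percentage point)

- the numbers in the tables scatter with a standard deviation of 1 percentage point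

- share of the Q used up at 30 min
- L at 30 min, in percent of the Q charged
- E at 30 min, in percent of the Q charged
- Z at 30 min, in percent of the Q charged

Keep the books on J. Each Q used takes one J, and each E takes a second. The last reading gives 1.30: this is the J price, the J spent per Q used up. At the start the price is one, since no E exists yet, and the first reading gives 1.06. Join the two ends: the flask stops where Q used times price equals the J charged.

Now turn the settings by hand. Time: with equal charges, J left is [Q] − [E], which reads 10.1% at 3.00 min and 2.30% at 6.00 min. That fall took 3.00 min, short against 30 min, so more time adds little, and J is the limiting reagent. J charge: the stop moves with it, so I reckon this flask stops at Q used 76.7% and E 23.3%, with [Q] equal to [E]. With less J, I read the price earlier on the same path. [Q] at fixed equivalents: I expect the clock to move and the stop to stay. Of the Q used that has not gone on to E, 53.3%, I give L its last reading, 39.0%, leaving 14.3% for Z.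

The forecast says “J runs out, with Q ≈ E” and gives Q used 76.5%, L 38.5%, E 23.5% and Z 14.5%.

The flask gives Q used 78.3%, L 39.6%, E 21.7% and Z 9.52%, a price of 1.28 against my 1.30.

    L ⇌ G (K = 0.190, k = 0.0250 s⁻¹)
    Q + J → L (k = 0.170 M⁻¹ s⁻¹)
    Q + J → Z (k = 0.0380 M⁻¹ s⁻¹)
    J + L → E (k = 0.0810 M⁻¹ s⁻¹)
    J + Z → E (k = 0.0930 M⁻¹ s⁻¹)

Z stands lower than my 14.3%, and G, which no reading showed, holds 7.53% of the Q charged. Now take the neighbouring flask, charged with 0.400 equiv of J, all else held. The run had spent 35.7% of J at the first reading and 71.0% at the second, so I use the early price, 1.06. That gives Q used 37.7% and E 2.24%. The neighbouring flask gives Q used 36.9% and E 3.07%, a price of 1.08.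

The earlier runs and the new flask are calculated with constants of no real substance; the scatter is artificial.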